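- Take the last L reading of each run, turn it into L formed per Z charged, and compare the runs.

in all of them: G 0.10 M
- red: Z 0.27 M; run made earlier
- teal: Z 0.60 M; run made earlier
- flask: Z 0.400 M; time 8.0 min

| run | time / min | L / % | X / % |
|---|---|---|---|
| red | 0.833 | 4.1 | 32.2 |
| red | 1.33 | 6.4 | 33.5 |
| red | 2.00 | 9.8 | 32.2 |
| red | 2.50 | 9.9 | 32.0 |
| red | 4.00 | 9.8 | 34.0 |
| red | 6.00 | 12.4 | 33.7 |
| red | 10.0 | 13.5 | 36.3 |
| teal | 0.833 | 11.4 | 33.8 |
| teal | 1.33 | 15.5 | 33.3 |
| teal | 2.00 | 16.3 | 33.8 |
| teal | 2.50 | 23.2 | 33.9 |
| teal | 4.00 | 23.3 | 34.5 |
| teal | 6.00 | 27.5 | 34.8 |
| teal | 10.0 | 26.0 | 34.9 |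

(readings scatter by 1 percentage point)

- given per volume of solution although it is solid: G
- at the start none of G is in solution
- X is what G becomes in solution
- X means what is dissolved; the solid is not counted in it

- south: doubling the amount of Z, all else as stated
- north: doubling the solubility of G, all else as stated
- south-west: doubling the dissolution coefficient of G, all else as stated

* how much L there is at 8.0 min, in percent of the G charged
* concentration of X in solution at 50 s, in percent of saturation
* the change that raises the amount of L at 8.0 min, in percent of the G charged most ("none" if none brings more than 2 percentage points) (south / north / south-west / none)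
* amount of L at 8.0 min, in percent of the G charged, after south-west

- X stays flat near 34.2% of the G charged in both runs, so L's rate follows Z. If whatever halts L is also first order in Z, dividing one rate by the other removes time and Z together.
- Red gives 5.00% and teal 4.33%. Their mean, 4.67%, is the Z-share (a selectivity factor), the fraction of the Z charged that ends as L.
- Teal's L reads 27.5% and 26.0% late on, so the flask's time lies on the plateau. With 4.00 equivalents of Z, the flask's L is reckoned at 18.7%.
- Is one number enough? Teal's share returns 11.7% for red against 13.5% read, a miss smaller than twice the scatter.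
- Doubled Z asks for 71.6% of the G charged as L plus X, less than the charge. Doubled solubility, with the share doubled too, asks for 106%, more than the charge, so this reckoning overdraws G there and ranks south first.
- X reads 96.4% of its plateau at the first readings of both runs, close to 50 s. The Z-share holds no dissolution term, so the reckoning for south-west stays at 18.7%.
- The forecast gives 19%, 96%, south and 19%, on the ground that “the plateau scales with Z”.
- The flask gives L 17.9%, X 98.1% of saturation, south as best with a gain of 17 percentage points, and 18.1% after south-west.

    G ⇌ X, rate k1*(cs1 - [X]) while solid is left; crystals form when [X] > cs1 (solubility = 34.0 mM, k = 0.260 /s)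
    L ⇌ J (K = 0.980, k = 0.00930 /s)
    X + Z → L (k = 0.0160 /M/s)
    Z → E (k = 0.00520 /s)

- At 8.0 min the flask holds J 16.5% beside L 17.9%, with Z down to 6.4% of its charge. The Z-share of 4.67% gave 18.7% for L, and the flask has 17.9%. The neighbour flask, charged with 0.24 M of Z, has 2.40 equiv, so the same share gives 11.2%; at the same time its Z is down to 6.4% of its charge, and it holds L 10.8%.

(The data stem from a simulated flask on assumed constants, noise included.)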